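Both halves come from dehydrocostus lactone; guaiane numbering is used, with primes for the spiro-ketone half. The spiro-cyclohexene (C2, C1, C10, C14, C15', C4') is disconnected to a 2-methylenecyclopentanol in which C2 of an s-cis-locked dienone (C3=O, C2=C1, C10=C14) is bonded to carbinol C3'. On Lewis-acid activation C15' attacks C14, closing a seven-membered ring (C2, C3', C4', C15', C14, C10, C1) as its C4' cation. A semipinacol 1,2-shift of C2 from C3' to C4' then expels C3' as the ketone and contracts this ring to the cyclohexene, setting the quaternary spiro centre stereospecifically. The step exploits the exocyclic enone C15'=C4'–C3'=O, used first at C3', then at C15'/C4'.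

Key step: step 12

Remarks: α is the face of H1, H5 and H7 (H6 is β); the lactone is C12(=O)–O–C6 with C11 bearing methyl C13. C10–H of the target is an epimerisable vinylogous α-position; it is assumed that the natural configuration (H10 β) is the one favoured on protonation, as argued in step 12. Compound 15 is drawn without the aluminium.

Step 1
Reactants: 1 dehydrocostus lactone
Product: 2 mokko lactone, (11S)-guaia-4(15),10(14)-dien-12,6α-olide
Conditions: NaBH4, MeOH, 0 °C
Reagents that add atoms: none
Why: Conjugate hydride reduction of the α-methylene-γ-lactone, the only electron-poor alkene, should give the 11S epimer (13-methyl α, H11 trans to H7), the usual outcome for this lactone class under protic borohydride conditions.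

Step 2
Reactants: 2 mokko lactone
Product: 3 (11S)-3α-hydroxyguaia-4(15),10(14)-dien-12,6α-olide
Conditions: SeO2 (0.5 equiv), t-BuOOH, CH2Cl2, 0 °C → rt
Reagents that add atoms: selenium dioxide O=[Se]=O (catalytic oxygen carrier); tert-butyl hydroperoxide CC(C)(C)OO (terminal oxygen source)
Why: Selenium dioxide allylic oxidation (ene reaction, then [2,3]-shift) should hydroxylate the C3 methylene next to the C4=C15 methylene on the convex α-face; this centre is removed in step 3.

Step 3
Reactants: 3 (11S)-3α-hydroxyguaia-4(15),10(14)-dien-12,6α-olide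
Product: 4 (11S)-3-oxoguaia-4(15),10(14)-dien-12,6α-olide
Conditions: Dess–Martin periodinane, CH2Cl2, 0 °C → rt
Reagents that add atoms: none
Why: Dess–Martin oxidation of the secondary allylic alcohol should give the exocyclic enone without touching the lactone or any stereocentre.

Step 4
Reactants: 4 (11S)-3-oxoguaia-4(15),10(14)-dien-12,6α-olide
Product: 6 (11S)-3-oxoguaia-1,4(15),10(14)-trien-12,6α-olide, via silyl dienol ether 5 (not isolated)
Conditions: TMSOTf, Et3N, CH2Cl2, 0 °C; then Pd(OAc)2 (1.1 equiv), MeCN, rt
Reagents that add atoms: none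
Why: Soft enolisation can only go towards C2, and Saegusa–Ito oxidation (β-hydride elimination of H1) should give the C1=C2 enone conjugated with C10=C14; 6 is both diene and dienophile and is used at once, cold and dilute.

Step 5
Reactants: 6 (11S)-3-oxoguaia-1,4(15),10(14)-trien-12,6α-olide
Product: 7 (11S)-2-iodo-3-oxoguaia-1,4(15),10(14)-trien-12,6α-olide
Conditions: I2 (1.5 equiv), pyridine/CH2Cl2, 0 °C → rt, dark
Reagents that add atoms: iodine II
Why: Pyridine-promoted α-iodination of an enone (addition, iodination, elimination) should place iodine on C2, the only α-CH of the enone.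

Step 6
Reactants: 7 (11S)-2-iodo-3-oxoguaia-1,4(15),10(14)-trien-12,6α-olide
Product: 8 (11S)-3β-hydroxy-2-iodoguaia-1,4(15),10(14)-trien-12,6α-olide
Conditions: NaBH4, CeCl3·7H2O, MeOH, −78 °C
Reagents that add atoms: none
Why: Luche 1,2-reduction (hydride from the α-face) masks the ketone as a carbinol and switches off the enone so that C2–I can be metallated; the C3 centre is removed again in step 11.

Step 7
Reactants: 1 dehydrocostus lactone
Product: 9 (11R)-guaia-4(15),10(14)-dien-12,6α-olide (11-epi-mokko lactone)
Conditions: H2 (50 atm), Ru(OAc)2[(S)-BINAP] (2 mol%), CH2Cl2, 50 °C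
Reagents that add atoms: none
Why: Carbonyl-directed asymmetric hydrogenation should reduce only the α-methylene lactone (the other methylenes lack a coordinating group), and the BINAP antipode that turns α-methylene-γ-butyrolactone into the (R)-α-methyl lactone should deliver H to the α-face of C11, setting 11R (13-methyl β).

Step 8
Reactants: 9 (11R)-guaia-4(15),10(14)-dien-12,6α-olide
Product: 10 (11R)-3α-hydroxyguaia-4(15),10(14)-dien-12,6α-olide
Conditions: SeO2 (0.5 equiv), t-BuOOH, CH2Cl2, 0 °C → rt
Reagents that add atoms: selenium dioxide O=[Se]=O (catalytic oxygen carrier); tert-butyl hydroperoxide CC(C)(C)OO (terminal oxygen source)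
Why: Selenium dioxide allylic oxidation at C3 as in step 2; the neutral conditions should leave the less stable 11R centre untouched.

Step 9
Reactants: 10 (11R)-3α-hydroxyguaia-4(15),10(14)-dien-12,6α-olide
Product: 11 (11R)-3-oxoguaia-4(15),10(14)-dien-12,6α-olide
Conditions: Dess–Martin periodinane, CH2Cl2, 0 °C → rt
Reagents that add atoms: none
Why: Dess–Martin oxidation as in step 3 should give the exocyclic enone whose C3' carbonyl and C4'=C15' alkene are both used later.

Step 10
Reactants: 8 (11S)-3β-hydroxy-2-iodoguaia-1,4(15),10(14)-trien-12,6α-olide; 11 (11R)-3-oxoguaia-4(15),10(14)-dien-12,6α-olide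
Product: 13 C2–C3' linked diol, via alkenylmagnesium alkoxide 12 (not isolated)
Conditions: 8, MeMgCl (1.0 equiv), THF, −40 °C; i-PrMgCl·LiCl (1.2 equiv), −20 → 0 °C; then LaCl3·2LiCl, 11, −40 → 0 °C; aq. NH4Cl
Reagents that add atoms: none
Why: Iodine–magnesium exchange on the alkoxide (turbo-Grignard) should give a chelated alkenylmagnesium that spares the lactones at low temperature, and its lanthanum-promoted 1,2-addition to the ketone of 11 should occur on the convex α-face of the cis-fused hydroazulenone (anti to C10' and C6'), setting C3' with C2 α and OH β.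

Step 11
Reactants: 13 C2–C3' linked diol
Product: 14 C2–C3' linked keto carbinol
Conditions: MnO2 (activated, excess), CH2Cl2, rt
Reagents that add atoms: none
Why: Manganese dioxide should oxidise only the secondary bis-allylic alcohol at C3 and leave the tertiary carbinol, restoring the dienone; 14 is used directly.

Step 12
Reactants: 14 C2–C3' linked keto carbinol
Product: 17 CNP0240988.1, via seven-membered zwitterion 15 (not isolated), via ring-contracted dienol 16 (not isolated)
Conditions: Me2AlCl (3 equiv), CH2Cl2 (0.01 M), −78 → −20 °C; then MeOH/Et3N, −20 °C → rt; aq. Rochelle salt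
Reagents that add atoms: none
Why: Proposed new method: Me2AlCl turns the tertiary carbinol into an aluminium alkoxide (which cannot ionise) that chelates and activates the C3 carbonyl, so that C14 of the s-cis-locked C2=C1–C10=C14 dienone becomes the electrophile; the 2-methylenecyclopentanol alkene attacks it through C15' (7-endo-trig closure of ring C2–C3'–C4'–C15'–C14–C10–C1) to give zwitterion 15 with a tertiary C4' cation, and the dienolate carbon C2 then migrates from C3' to C4' (semipinacol 1,2-shift, formally through a donor–acceptor cyclopropanol), which pushes C3' out of the ring as the ketone and contracts the seven- to the six-membered ring (16). The closest known reaction types are the Prins–pinacol cascade and Lewis acid-initiated enone–olefin cyclisations that end in 1,2-shifts; a 1,6-addition to a dienone ending in a ring-contracting vinyl shift has not been shown. The spiro centre C4' is set stereospecifically by the carbinol C3': C2 lies on the α-face of C3' and shifts suprafacially to the α-lobe of the C4' cation, so that C15' ends β. Attack at C14 and not at the exocyclic enone carbon C15 is secured by geometry, since C14 lies peri to C2 whereas closure on C15 would need a bridgehead enolate, and only the C4'=C15' alkene can reach. C10 is protonated at the γ-position of dienolate 16 on its β-face, anti to the C5' arm of the spiro ring, and Et3N moves any deconjugated ketone into conjugation.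

Compound list
1 | dehydrocostus lactone, guaia-4(15),10(14),11(13)-trien-12,6α-olide (H1α, H5α, H6β, H7α) | C=C1CC[C@H]2C(=C)CC[C@@H]3[C@H](OC(=O)C3=C)[C@H]21 | starting material
2 | mokko lactone, (11S)-guaia-4(15),10(14)-dien-12,6α-olide (H11β, 13-methyl α) | C=C1CC[C@H]2C(=C)CC[C@@H]3[C@H](OC(=O)[C@H]3C)[C@H]21 | intermediate
3 | (11S)-3α-hydroxyguaia-4(15),10(14)-dien-12,6α-olide | C=C1[C@H](O)C[C@H]2C(=C)CC[C@@H]3[C@H](OC(=O)[C@H]3C)[C@H]21 | intermediate
4 | (11S)-3-oxoguaia-4(15),10(14)-dien-12,6α-olide | C=C1C(=O)C[C@H]2C(=C)CC[C@@H]3[C@H](OC(=O)[C@H]3C)[C@H]21 | intermediate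
5 | (11S)-3-(trimethylsilyloxy)guaia-2,4(15),10(14)-trien-12,6α-olide (not isolated) | C=C1C(O[Si](C)(C)C)=C[C@H]2C(=C)CC[C@@H]3[C@H](OC(=O)[C@H]3C)[C@H]21 | intermediate
6 | (11S)-3-oxoguaia-1,4(15),10(14)-trien-12,6α-olide | C=C1C(=O)C=C2C(=C)CC[C@@H]3[C@H](OC(=O)[C@H]3C)[C@H]21 | intermediate
7 | (11S)-2-iodo-3-oxoguaia-1,4(15),10(14)-trien-12,6α-olide | C=C1C(=O)C(I)=C2C(=C)CC[C@@H]3[C@H](OC(=O)[C@H]3C)[C@H]21 | intermediate
8 | (11S)-3β-hydroxy-2-iodoguaia-1,4(15),10(14)-trien-12,6α-olide | C=C1[C@@H](O)C(I)=C2C(=C)CC[C@@H]3[C@H](OC(=O)[C@H]3C)[C@H]21 | intermediate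
9 | (11R)-guaia-4(15),10(14)-dien-12,6α-olide (H11α, 13-methyl β; 11-epi-mokko lactone) | C=C1CC[C@H]2C(=C)CC[C@@H]3[C@H](OC(=O)[C@@H]3C)[C@H]21 | intermediate
10 | (11R)-3α-hydroxyguaia-4(15),10(14)-dien-12,6α-olide | C=C1[C@H](O)C[C@H]2C(=C)CC[C@@H]3[C@H](OC(=O)[C@@H]3C)[C@H]21 | intermediate
11 | (11R)-3-oxoguaia-4(15),10(14)-dien-12,6α-olide | C=C1C(=O)C[C@H]2C(=C)CC[C@@H]3[C@H](OC(=O)[C@@H]3C)[C@H]21 | intermediate
12 | 2-chloromagnesio derivative of 8 as its chloromagnesium 3-alkoxide (not isolated) | C=C1[C@@H](O[Mg]Cl)C([Mg]Cl)=C2C(=C)CC[C@@H]3[C@H](OC(=O)[C@H]3C)[C@H]21 | intermediate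
13 | diol: the (11S)-3β-hydroxy-1,4(15),10(14)-triene unit bonded through C2 to C3' of the (11'R)-3'β-hydroxy-4'(15'),10'(14')-diene unit, C2 on the α-face of C3' | C=C1[C@](O)(C4=C5C(=C)CC[C@@H]6[C@H](OC(=O)[C@H]6C)[C@H]5C(=C)[C@H]4O)C[C@H]2C(=C)CC[C@@H]3[C@H](OC(=O)[C@@H]3C)[C@H]21 | intermediate
14 | keto carbinol: as 13 with C3 oxidised to the ketone (3-oxo-1,4(15),10(14)-triene bonded through C2 to the tertiary carbinol C3') | C=C1[C@](O)(C4=C5C(=C)CC[C@@H]6[C@H](OC(=O)[C@H]6C)[C@H]5C(=C)C4=O)C[C@H]2C(=C)CC[C@@H]3[C@H](OC(=O)[C@@H]3C)[C@H]21 | intermediate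
15 | seven-membered zwitterion: C15'–C14 bond formed, C4' cation, C3 dienolate (C3–O⁻, C2=C3, C1=C10), C3' carbinol still bonded to C2 (not isolated, drawn without Al) | C7[C+]1[C@](O)(C4=C([O-])C(=C)[C@H]5C4=C(C7)CC[C@@H]6[C@@H]5OC(=O)[C@H]6C)C[C@H]2C(=C)CC[C@@H]3[C@H](OC(=O)[C@@H]3C)[C@H]21 | intermediate
16 | ring-contracted dienol: spiro-cyclohexene closed (C2–C4' bond, C3' ketone), left half as C3 dienol with C2=C3 and C1=C10 (aluminium dienolate, not isolated) | C=C1C(O)=C2C3=C(CC[C@@H]4[C@H](OC(=O)[C@H]4C)[C@@H]13)CC[C@]21C(=O)C[C@H]2C(=C)CC[C@@H]3[C@H](OC(=O)[C@@H]3C)[C@H]21 | intermediate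
17 | CNP0240988.1 | C=C1C(=O)C2=C3[C@@H](CC[C@@H]4[C@H](OC(=O)[C@H]4C)[C@@H]13)CC[C@]21C(=O)C[C@H]2C(=C)CC[C@@H]3[C@H](OC(=O)[C@@H]3C)[C@H]21 | target

Total steps: 12. Longest linear sequence: 9 steps (steps 1–6, 10, 11, 12) from dehydrocostus lactone.

Steps most likely to fail

1. Step 12. The cationic closure may be outrun by loss of the bis-allylic carbinol (ionisation, elimination) or by intermolecular cycloaddition of the dienone, and the final protonation may give the wrong face at C10. Fallback with known chemistry: setting out from dienone 6 and enone 11 (in excess), a thermal Diels–Alder reaction (toluene, concentrated, 40–60 °C, BHT) between the s-cis diene C2=C1–C10=C14 and the exocyclic enone C4'=C15', approached on its α-face, should give the deconjugated Diels–Alder adduct F1. Et3N in CH2Cl2 then conjugates F1 through dienol 16, so the fallback comes back at 17. It gives up the cross-selectivity of the tethered route (6 can also add to itself) and the stereospecific 1,2-shift, so it is held in reserve.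

2. Step 10. The alkenylmagnesium may attack a lactone, enolise or add 1,4 to ketone 11, or add with poor facial selectivity. Fallback: setting out from 8, silylation (TBSCl, imidazole, DMF) gives the silyl ether F2. Iodine–lithium exchange (t-BuLi, 2 equiv, Et2O/THF, −100 °C) gives the alkenyllithium F3, which is transmetallated with CeCl3 and added to 11 at −78 °C to give the silyl-protected adduct F4. TBAF in THF then returns to the route at diol 13.

3. Step 7. Hydrogen delivery at C11 may lose facial selectivity if the substrate bias opposes the catalyst, or another methylene may be reduced. Fallback: setting out from mokko lactone 2, deprotonation (LDA, THF, −78 °C) gives the lithium lactone enolate F5. Kinetic protonation at −78 °C with a hindered phenol (2,6-di-tert-butyl-4-methylphenol), on the face trans to C8, should give 9, and recovered 2 is recycled; the route is rejoined at 9.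

Further compounds
F1 | step 12 | Diels–Alder adduct of 6 and 11, the 1(10)-ene isomer of 17 with C2–H (C2 drawn for α-face approach to the diene, erased on conjugation) | C=C1C(=O)[C@H]2C3=C(CC[C@@H]4[C@H](OC(=O)[C@H]4C)[C@@H]13)CC[C@]21C(=O)C[C@H]2C(=C)CC[C@@H]3[C@H](OC(=O)[C@@H]3C)[C@H]21
F2 | step 10 | 3-O-tert-butyldimethylsilyl ether of 8 | C=C1[C@@H](O[Si](C)(C)C(C)(C)C)C(I)=C2C(=C)CC[C@@H]3[C@H](OC(=O)[C@H]3C)[C@H]21
F3 | step 10 | 2-lithio derivative of F2 | C=C1[C@@H](O[Si](C)(C)C(C)(C)C)C([Li])=C2C(=C)CC[C@@H]3[C@H](OC(=O)[C@H]3C)[C@H]21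
F4 | step 10 | 3-O-tert-butyldimethylsilyl ether of 13 | C=C1[C@](O)(C4=C5C(=C)CC[C@@H]6[C@H](OC(=O)[C@H]6C)[C@H]5C(=C)[C@H]4O[Si](C)(C)C(C)(C)C)C[C@H]2C(=C)CC[C@@H]3[C@H](OC(=O)[C@@H]3C)[C@H]21
F5 | step 7 | lithium lactone enolate of 2 | [Li+].C=C1CC[C@H]2C(=C)CC[C@@H]3[C@H](OC([O-])=C3C)[C@H]21
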